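**Retrosynthetic overview** (ring A numbering: C1 = CMe2, C3 = acetoxy carbon, C4 = CH2 next to the methyl‑bearing C5, C6 = alkyne‑bearing carbon)

- Last bond: Stille coupling at the butenolide α‑carbon joins the ring B alkenylstannane 34 to bromo‑ylidenebutenolide 24. The (Z)‑ylidene lactone comes from a vinylogous aldol/elimination on polyenal 18, and the polyene from Horner–Wadsworth–Emmons and Wittig steps.
- Both six‑membered rings come from one enol triflate 9: Sonogashira coupling gives ring A–C≡C, while formylation and Sharpless epoxidation give ring B.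
- Triflate 9 comes from (4R,6R)‑4‑hydroxy‑2,2,6‑trimethylcyclohexanone 7, and 7 from dione 6. The key disconnection is C3–C4 of the carbocycle: an intramolecular Stetter reaction of the acyclic, achiral keto‑aldehyde 5.
- Enabling feature: C3 (O‑bearing) and C6 (a masked ketone, later enol triflate then alkyne) are 1,4‑related across C4–C5, so the ring is a latent cyclohexane‑1,4‑dione. C3 can therefore act as an acyl anion toward C4 of a C4=C5–C6=O enone, and the quaternary C1 blocks enolisation on its side and favours closure.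
- Order of ring formation: carbocycle (step 4, used for both rings), then the ring B epoxide (step 17), then the butenolide (step 14).

Key step: step 4

The enantiomer of the aminoindanol‑derived triazolium salt that gives the (R)‑dione is used in step 4.

**Step 1**
Reactants: 1 2,2-dimethylpent-4-enal; 2 isopropenylmagnesium bromide
Product: 3 rac-2,4,4-trimethylhepta-1,6-dien-3-ol
Conditions: THF, 0 °C → rt; then H2O
Reagents that add atoms: none
Why: Grignard 1,2‑addition to a non‑enolisable aldehyde; the carbinol centre forms as a racemate and is erased in step 2.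

**Step 2**
Reactants: 3 rac-2,4,4-trimethylhepta-1,6-dien-3-ol
Product: 4 2,4,4-trimethylhepta-1,6-dien-3-one
Conditions: Dess–Martin periodinane, CH2Cl2, rt
Reagents that add atoms: none
Why: Dess–Martin oxidation of a hindered allylic alcohol under neutral conditions should give the enone without touching either alkene.

**Step 3**
Reactants: 4 2,4,4-trimethylhepta-1,6-dien-3-one
Product: 5 3,3,5-trimethyl-4-oxohex-5-enal
Conditions: O3, CH2Cl2, −78 °C (Sudan Red 7B end‑point); then PPh3, −78 °C → rt
Reagents that add atoms: ozone, [O-][O+]=O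
Why: Ozonolysis dosed to an indicator end‑point should cleave the isolated, electron‑rich monosubstituted alkene and leave the electron‑poor enone C=C.

**Step 4 (key step)**
Reactants: 5 3,3,5-trimethyl-4-oxohex-5-enal
Product: 6 (6R)-2,2,6-trimethylcyclohexane-1,4-dione
Conditions: cis-2-(pentafluorophenyl)-5a,10b-dihydro-4H,6H-indeno[2,1-b][1,2,4]triazolo[4,3-d][1,4]oxazin-2-ium tetrafluoroborate (10 mol%, as whichever enantiomer delivers (R)-6), KN(SiMe3)2 (9 mol%), toluene, 0 °C → 23 °C
Reagents that add atoms: none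
Why: Proposed new method: the triazolylidene adds to the aldehyde (C3) to give a Breslow intermediate whose acyl‑anion carbon attacks the unsubstituted β‑carbon (C4) of the tethered isopropenyl ketone, the enolate is protonated at C5 and the carbene is expelled to leave the 1,4‑dione; the closest known reaction type is the catalytic asymmetric intramolecular Stetter reaction of aliphatic aldehydes onto α‑substituted Michael acceptors, which is established for exo closures with the acceptor carbonyl outside the ring. The one ring closes in the 6‑endo‑trig mode (C3 onto C4, with the enone C=C and C=O ending inside the new ring), reachable from the s‑trans enone and favoured by the gem‑dimethyl group at C1. The only new stereocentre, C5, is set when the hydroxyl proton of the carbene‑bound tetrahedral intermediate at C3 is passed intramolecularly to the enolate carbon two atoms away, so the chiral carbene fixes the face of protonation. The step needs conjugate acylation to outrun benzoin and aldol paths and needs C5 to keep its configuration: the terminal CH2 acceptor makes C–C formation fast, and base is present only in the sub‑stoichiometric amount that frees the carbene, so the single enolisable stereocentre of the product should not equilibrate.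

**Step 5**
Reactants: 6 (6R)-2,2,6-trimethylcyclohexane-1,4-dione
Product: 7 (4R,6R)-4-hydroxy-2,2,6-trimethylcyclohexan-1-one
Conditions: K[HB(s-Bu)3], THF, −78 °C; then H2O
Reagents that add atoms: none
Why: Substrate‑controlled hydride reduction: the bulky borohydride should reduce only the unhindered C4 ketone and attack equatorially, away from the axial methyl of the gem‑dimethyl group, giving the axial alcohol trans to the C6 methyl; C6 thereby relays its configuration to the carbinol carbon.

**Step 6**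
Reactants: 7 (4R,6R)-4-hydroxy-2,2,6-trimethylcyclohexan-1-one
Product: 8 (1R,3R)-3,5,5-trimethyl-4-oxocyclohexyl acetate
Conditions: Ac2O, pyridine, 4-(dimethylamino)pyridine (cat.), CH2Cl2, rt
Reagents that add atoms: acetic anhydride, CC(=O)OC(C)=O
Why: Nucleophile‑catalysed O‑acylation; no stereocentre is touched.

**Step 7**
Reactants: 8 (1R,3R)-3,5,5-trimethyl-4-oxocyclohexyl acetate
Product: 9 (1R)-3,5,5-trimethyl-4-{[(trifluoromethyl)sulfonyl]oxy}cyclohex-3-en-1-yl acetate
Conditions: Tf2O, 2,6-di-tert-butyl-4-methylpyridine, CH2Cl2, 0 °C → rt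
Reagents that add atoms: trifluoromethanesulfonic anhydride, O=S(=O)(OS(=O)(=O)C(F)(F)F)C(F)(F)F
Why: Enol triflate formation with a non‑nucleophilic base; the ketone can enolise only toward the methyl‑bearing carbon (the other α‑carbon is quaternary), so the tetrasubstituted triflate is regiodefined, the relay stereocentre is erased and the acetate is spared.

**Step 8**
Reactants: 9 enol triflate; 10 (2E)-3-methylpent-2-en-4-yn-1-ol
Product: 11 (1R)-4-[(3E)-5-hydroxy-3-methylpent-3-en-1-yn-1-yl]-3,5,5-trimethylcyclohex-3-en-1-yl acetate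
Conditions: Pd(PPh3)4 (5 mol%), CuI (10 mol%), iPr2NH, DMF, 40 °C
Reagents that add atoms: none
Why: Sonogashira coupling of an enol triflate with a terminal enyne; alkene geometry, acetate and free hydroxyl are not affected.

**Step 9**
Reactants: 11 C15 allylic alcohol
Product: 12 (1R)-4-[(3E)-5-bromo-3-methylpent-3-en-1-yn-1-yl]-3,5,5-trimethylcyclohex-3-en-1-yl acetate
Conditions: CBr4, PPh3, CH2Cl2, 0 °C
Reagents that add atoms: carbon tetrabromide, BrC(Br)(Br)Br
Why: Appel bromination of a primary allylic alcohol under neutral SN2 conditions should keep the alkene geometry.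

**Step 10**
Reactants: 12 C15 allylic bromide
Product: 13 (1R)-4-[(3E)-5-(diethoxyphosphoryl)-3-methylpent-3-en-1-yn-1-yl]-3,5,5-trimethylcyclohex-3-en-1-yl acetate
Conditions: P(OEt)3 (neat), 90 °C
Reagents that add atoms: triethyl phosphite, CCOP(OCC)OCC
Why: Michaelis–Arbuzov reaction of a primary allylic bromide.

**Step 11**
Reactants: 13 C15 phosphonate; 14 (2E)-4,4-dimethoxybut-2-enal
Product: 16 (1R)-3,5,5-trimethyl-4-[(3E,5E,7E)-3-methyl-9-oxonona-3,5,7-trien-1-yn-1-yl]cyclohex-3-en-1-yl acetate, via dimethyl acetal 15 (not isolated)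
Conditions: NaN(SiMe3)2, THF, −78 °C → 0 °C; then 1 M aq. HCl, THF, 0 °C
Reagents that add atoms: water, O
Why: Horner–Wadsworth–Emmons olefination of an allylic phosphonate anion with an enal is E‑selective, and the dienyl dimethyl acetal should hydrolyse under acid mild enough to spare the acetate.

**Step 12**
Reactants: 16 C19 aldehyde; 17 2-(triphenyl-λ5-phosphanylidene)propanal
Product: 18 (1R)-4-[(3E,5E,7E,9E)-3,10-dimethyl-11-oxoundeca-3,5,7,9-tetraen-1-yn-1-yl]-3,5,5-trimethylcyclohex-3-en-1-yl acetate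
Conditions: toluene, 60 °C
Reagents that add atoms: none
Why: Wittig reaction of a stabilised ylide gives the (E)‑α‑methyl enal; the α‑branched product aldehyde is less reactive than 16, so one homologation is expected.

**Step 13**
Reactants: 19 furan-2(5H)-one
Product: 21 3-bromofuran-2(5H)-one, via dibromolactone 20 (not isolated)
Conditions: Br2, CH2Cl2, 0 °C → rt; then Et3N, 0 °C
Reagents that add atoms: bromine, BrBr
Why: Bromine addition to the butenolide C=C followed by base‑induced loss of HBr (acidic α‑proton) gives the α‑bromobutenolide.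

**Step 14**
Reactants: 18 C22 aldehyde; 21 3-bromofuran-2(5H)-one
Product: 24 (1R)-4-[(3E,5E,7E,9E)-11-[(2Z)-4-bromo-5-oxofuran-2(5H)-ylidene]-3,10-dimethylundeca-3,5,7,9-tetraen-1-yn-1-yl]-3,5,5-trimethylcyclohex-3-en-1-yl acetate, via silyloxyfuran 22 (not isolated), via silyl aldol adduct 23 (not isolated)
Conditions: 21, TBSOTf, Et3N, CH2Cl2, 0 °C; then 18, −78 °C → 0 °C; then DBU, rt
Reagents that add atoms: none
Why: Vinylogous Mukaiyama aldol of the in situ 2‑silyloxyfuran at its γ‑carbon, then E1cB loss of silanolate; under DBU the (Z)‑ylidene (chain cis to the ring oxygen) is the thermodynamically preferred isomer because it avoids the clash with the butenolide β‑hydrogen.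

**Step 15**
Reactants: 9 enol triflate
Product: 25 (1R)-4-formyl-3,5,5-trimethylcyclohex-3-en-1-yl acetate
Conditions: CO (1 atm), Bu3SnH (slow addition), Pd(PPh3)4 (5 mol%), LiCl, THF, 50 °C
Reagents that add atoms: carbon monoxide, [C-]#[O+]
Why: Palladium‑catalysed reductive carbonylation (formylation) of an enol triflate: oxidative addition, CO insertion, hydride transfer from tin.

**Step 16**
Reactants: 25 ring aldehyde
Product: 26 (1R)-4-(hydroxymethyl)-3,5,5-trimethylcyclohex-3-en-1-yl acetate
Conditions: NaBH4, CeCl3·7H2O, MeOH, −20 °C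
Reagents that add atoms: none
Why: Luche 1,2‑reduction of the enal; the acetate should survive at low temperature.

**Step 17**
Reactants: 26 allylic alcohol
Product: 27 (1R,4S,6R)-1-(hydroxymethyl)-2,2,6-trimethyl-7-oxabicyclo[4.1.0]heptan-4-yl acetate
Conditions: Ti(OiPr)4 (30 mol%), D-(−)-diethyl tartrate (36 mol%), t-BuOOH, 4 Å molecular sieves, CH2Cl2, −20 °C
Reagents that add atoms: tert-butyl hydroperoxide, CC(C)(C)OO
Why: Sharpless asymmetric epoxidation; this tartrate antipode should deliver oxygen to the ring face anti to the acetoxy group, which is also the face the substrate prefers (matched case), setting both epoxide carbons.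

**Step 18**
Reactants: 27 epoxy alcohol
Product: 28 (1S,4S,6R)-1-formyl-2,2,6-trimethyl-7-oxabicyclo[4.1.0]heptan-4-yl acetate
Conditions: Dess–Martin periodinane, pyridine, CH2Cl2, 0 °C → rt
Reagents that add atoms: none
Why: Dess–Martin oxidation, buffered so that the epoxide is not opened; the aldehyde has no α‑hydrogen and cannot epimerise.

**Step 19**
Reactants: 29 dibromomethane; 30 tributyltin chloride
Product: 32 tributyl(dibromomethyl)stannane, via dibromomethyllithium 31 (not isolated)
Conditions: LiN(iPr)2, THF/Et2O, −100 °C; then 30, −100 °C → −78 °C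
Reagents that add atoms: none
Why: Deprotonation of dibromomethane gives a lithium carbenoid that is trapped by the tin chloride faster than it decomposes at −100 °C.

**Step 20**
Reactants: 28 epoxy aldehyde; 32 tributyl(dibromomethyl)stannane
Product: 33 (1S,4S,6R)-2,2,6-trimethyl-1-[(E)-2-(tributylstannyl)ethenyl]-7-oxabicyclo[4.1.0]heptan-4-yl acetate
Conditions: CrCl2, LiI, DMF/THF, rt, dark
Reagents that add atoms: none
Why: Takai‑type chromium olefination with a stannyl gem‑dihalide; addition of the gem‑dichromium species and elimination should give the (E)‑alkenylstannane, and divalent chromium tolerates epoxide and acetate.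

**Step 21**
Reactants: 33 acetoxy alkenylstannane
Product: 34 (1S,4S,6R)-2,2,6-trimethyl-1-[(E)-2-(tributylstannyl)ethenyl]-7-oxabicyclo[4.1.0]heptan-4-ol
Conditions: K2CO3 (cat.), MeOH, rt
Reagents that add atoms: none
Why: Base‑catalysed transesterification removes the acetate; alkenylstannane and tetrasubstituted epoxide are stable to mild carbonate.

**Step 22**
Reactants: 24 bromo‑ylidenebutenolide; 34 hydroxy alkenylstannane
Product: 35 pyrrhoxanthin
Conditions: Pd2(dba)3 (5 mol%), AsPh3 (40 mol%), N-methylpyrrolidone, rt → 40 °C, dark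
Reagents that add atoms: none
Why: Stille coupling of an α‑bromobutenolide with an alkenylstannane proceeds with retention of geometry in both partners under neutral conditions that should tolerate acetate, free hydroxyl, epoxide and the (Z)‑ylidene lactone.

**Compound list**

1 | 2,2-dimethylpent-4-enal | C=CCC(C)(C)C=O | starting material
2 | isopropenylmagnesium bromide | CC(=C)[Mg]Br | starting material
3 | rac-2,4,4-trimethylhepta-1,6-dien-3-ol | C=C(C)C(O)C(C)(C)CC=C | intermediate
4 | 2,4,4-trimethylhepta-1,6-dien-3-one | C=C(C)C(=O)C(C)(C)CC=C | intermediate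
5 | 3,3,5-trimethyl-4-oxohex-5-enal | C=C(C)C(=O)C(C)(C)CC=O | intermediate
6 | (6R)-2,2,6-trimethylcyclohexane-1,4-dione | O=C1C(C)(C)CC(=O)C[C@H]1C | intermediate
7 | (4R,6R)-4-hydroxy-2,2,6-trimethylcyclohexan-1-one | O=C1C(C)(C)C[C@H](O)C[C@H]1C | intermediate
8 | (1R,3R)-3,5,5-trimethyl-4-oxocyclohexyl acetate | O=C1C(C)(C)C[C@H](OC(C)=O)C[C@H]1C | intermediate
9 | (1R)-3,5,5-trimethyl-4-{[(trifluoromethyl)sulfonyl]oxy}cyclohex-3-en-1-yl acetate | CC(=O)O[C@@H]1CC(C)=C(OS(=O)(=O)C(F)(F)F)C(C)(C)C1 | intermediate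
10 | (2E)-3-methylpent-2-en-4-yn-1-ol | C#C/C(C)=C/CO | starting material
11 | (1R)-4-[(3E)-5-hydroxy-3-methylpent-3-en-1-yn-1-yl]-3,5,5-trimethylcyclohex-3-en-1-yl acetate | CC(=O)O[C@@H]1CC(C)=C(C#C/C(C)=C/CO)C(C)(C)C1 | intermediate
12 | (1R)-4-[(3E)-5-bromo-3-methylpent-3-en-1-yn-1-yl]-3,5,5-trimethylcyclohex-3-en-1-yl acetate | CC(=O)O[C@@H]1CC(C)=C(C#C/C(C)=C/CBr)C(C)(C)C1 | intermediate
13 | (1R)-4-[(3E)-5-(diethoxyphosphoryl)-3-methylpent-3-en-1-yn-1-yl]-3,5,5-trimethylcyclohex-3-en-1-yl acetate | CC(=O)O[C@@H]1CC(C)=C(C#C/C(C)=C/CP(=O)(OCC)OCC)C(C)(C)C1 | intermediate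
14 | (2E)-4,4-dimethoxybut-2-enal | O=C/C=C/C(OC)OC | starting material
15 | (1R)-4-[(3E,5E,7E)-9,9-dimethoxy-3-methylnona-3,5,7-trien-1-yn-1-yl]-3,5,5-trimethylcyclohex-3-en-1-yl acetate | CC(=O)O[C@@H]1CC(C)=C(C#C/C(C)=C/C=C/C=C/C(OC)OC)C(C)(C)C1 | intermediate
16 | (1R)-3,5,5-trimethyl-4-[(3E,5E,7E)-3-methyl-9-oxonona-3,5,7-trien-1-yn-1-yl]cyclohex-3-en-1-yl acetate | CC(=O)O[C@@H]1CC(C)=C(C#C/C(C)=C/C=C/C=C/C=O)C(C)(C)C1 | intermediate
17 | 2-(triphenyl-λ5-phosphanylidene)propanal | CC(C=O)=P(c1ccccc1)(c1ccccc1)c1ccccc1 | starting material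
18 | (1R)-4-[(3E,5E,7E,9E)-3,10-dimethyl-11-oxoundeca-3,5,7,9-tetraen-1-yn-1-yl]-3,5,5-trimethylcyclohex-3-en-1-yl acetate | CC(=O)O[C@@H]1CC(C)=C(C#C/C(C)=C/C=C/C=C/C=C(C)/C=O)C(C)(C)C1 | intermediate
19 | furan-2(5H)-one | O=C1OCC=C1 | starting material
20 | trans-3,4-dibromooxolan-2-one | O=C1OCC(Br)C1Br | intermediate
21 | 3-bromofuran-2(5H)-one | O=C1OCC=C1Br | intermediate
22 | [(3-bromofuran-2-yl)oxy](tert-butyl)dimethylsilane | CC(C)(C)[Si](C)(C)Oc1occc1Br | intermediate
23 | (1R)-4-[(3E,5E,7E,9E)-11-(4-bromo-5-oxo-2,5-dihydrofuran-2-yl)-11-[(tert-butyldimethylsilyl)oxy]-3,10-dimethylundeca-3,5,7,9-tetraen-1-yn-1-yl]-3,5,5-trimethylcyclohex-3-en-1-yl acetate (diastereomer mixture at the two new centres) | CC(=O)O[C@@H]1CC(C)=C(C#C/C(C)=C/C=C/C=C/C=C(C)/C(O[Si](C)(C)C(C)(C)C)C2OC(=O)C(Br)=C2)C(C)(C)C1 | intermediate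
24 | (1R)-4-[(3E,5E,7E,9E)-11-[(2Z)-4-bromo-5-oxofuran-2(5H)-ylidene]-3,10-dimethylundeca-3,5,7,9-tetraen-1-yn-1-yl]-3,5,5-trimethylcyclohex-3-en-1-yl acetate | CC(=O)O[C@@H]1CC(C)=C(C#C/C(C)=C/C=C/C=C/C=C(C)/C=C2C=C(Br)C(=O)O/2)C(C)(C)C1 | intermediate
25 | (1R)-4-formyl-3,5,5-trimethylcyclohex-3-en-1-yl acetate | CC(=O)O[C@@H]1CC(C)=C(C=O)C(C)(C)C1 | intermediate
26 | (1R)-4-(hydroxymethyl)-3,5,5-trimethylcyclohex-3-en-1-yl acetate | CC(=O)O[C@@H]1CC(C)=C(CO)C(C)(C)C1 | intermediate
27 | (1R,4S,6R)-1-(hydroxymethyl)-2,2,6-trimethyl-7-oxabicyclo[4.1.0]heptan-4-yl acetate | OC[C@@]12O[C@]1(C)C[C@@H](OC(C)=O)CC2(C)C | intermediate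
28 | (1S,4S,6R)-1-formyl-2,2,6-trimethyl-7-oxabicyclo[4.1.0]heptan-4-yl acetate | O=C[C@@]12O[C@]1(C)C[C@@H](OC(C)=O)CC2(C)C | intermediate
29 | dibromomethane | BrCBr | starting material
30 | tributyltin chloride | CCCC[Sn](Cl)(CCCC)CCCC | starting material
31 | dibromomethyllithium | [Li]C(Br)Br | intermediate
32 | tributyl(dibromomethyl)stannane | CCCC[Sn](CCCC)(CCCC)C(Br)Br | intermediate
33 | (1S,4S,6R)-2,2,6-trimethyl-1-[(E)-2-(tributylstannyl)ethenyl]-7-oxabicyclo[4.1.0]heptan-4-yl acetate | CCCC[Sn](CCCC)(CCCC)/C=C/[C@@]12O[C@]1(C)C[C@@H](OC(C)=O)CC2(C)C | intermediate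
34 | (1S,4S,6R)-2,2,6-trimethyl-1-[(E)-2-(tributylstannyl)ethenyl]-7-oxabicyclo[4.1.0]heptan-4-ol | CCCC[Sn](CCCC)(CCCC)/C=C/[C@@]12O[C@]1(C)C[C@@H](O)CC2(C)C | intermediate
35 | pyrrhoxanthin: (1R)-4-[(3E,5E,7E,9E)-11-[(2Z)-4-{(E)-2-[(1S,4S,6R)-4-hydroxy-2,2,6-trimethyl-7-oxabicyclo[4.1.0]heptan-1-yl]ethenyl}-5-oxofuran-2(5H)-ylidene]-3,10-dimethylundeca-3,5,7,9-tetraen-1-yn-1-yl]-3,5,5-trimethylcyclohex-3-en-1-yl acetate | CC(=O)O[C@@H]1CC(C)=C(C#C/C(C)=C/C=C/C=C/C=C(C)/C=C2C=C(/C=C/[C@@]34O[C@]3(C)C[C@@H](O)CC4(C)C)C(=O)O/2)C(C)(C)C1 | target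

**Step count**

Total: 22 steps. Longest linear sequence: 14 steps (steps 1–12, 14, 22; the ring B branch, steps 1–7, 15–18, 20–22, is equally long).

**Steps most likely to fail**

1. Step 4 (proposed new method). The carbene may fail to turn over in the endo mode, being diverted into benzoin or aldol oligomerisation or conjugate addition to the enone. Protonation at C5 may also show poor facial selectivity, or the product may racemise by enolisation. The fallback uses known chemistry and sets out from 5. Reductive ketyl–olefin cyclisation with SmI2 (THF/t‑BuOH, −78 °C) joins the aldehyde carbon to the enone β‑carbon and should give rac‑4‑hydroxy‑2,2,6‑trimethylcyclohexan‑1‑one F1 as a cis/trans mixture. Excess IBX in DMSO at 70 °C then oxidises the alcohol and dehydrogenates the dione to 2,6,6‑trimethylcyclohex‑2‑ene‑1,4‑dione F2. Enantioselective C=C reduction of F2 with fermenting baker's yeast (ene‑reductase) returns to the route at dione 6.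

2. Step 14. The silyl triflate may erode the polyene, the silyloxyfuran may add in conjugate fashion to the polyenal, or elimination may stop at a Z/E mixture of the ylidene. The fallback sets out from 16 and builds the lactone by cross‑coupling instead. Horner–Wadsworth–Emmons reaction with diethyl [4‑(trimethylsilyl)but‑3‑yn‑2‑yl]phosphonate gives (1R)‑4‑[(3E,5E,7E,9E)‑3,10‑dimethyl‑12‑(trimethylsilyl)dodeca‑3,5,7,9‑tetraene‑1,11‑diyn‑1‑yl]‑3,5,5‑trimethylcyclohex‑3‑en‑1‑yl acetate F3 (E isomer separated). Desilylation with Bu4NF/AcOH gives the terminal diyne F4. Tandem Sonogashira coupling and 5‑exo‑dig lactonisation with (E)‑2,3‑dibromoacrylic acid (Pd(PPh3)4, CuI, Et3N, MeCN) couples at the β‑bromide cis to the carboxyl group; anti addition of the carboxylate across the alkyne gives the (Z)‑ylidene, returning to the route at 24.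

3. Step 22. Transmetalation of the hindered stannane may be slow, zerovalent palladium may ionise the alkenyl epoxide, or the polyene may isomerise during a long reaction. The fallback changes the order of bond formation and sets out from 34 and 21. Stille coupling of these two small, robust partners gives 3‑{(E)‑2‑[(1S,4S,6R)‑4‑hydroxy‑2,2,6‑trimethyl‑7‑oxabicyclo[4.1.0]heptan‑1‑yl]ethenyl}furan‑2(5H)‑one F5. Vinylogous aldol/elimination of F5 with aldehyde 18 (TBSOTf in excess, Et3N; then 18; then DBU) silylates the hydroxyl as well and gives the O‑tert‑butyldimethylsilyl ether of pyrrhoxanthin F6. Bu4NF buffered with AcOH removes the silyl group and returns to the route at 35, so the last C–C bond is made without a metal.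

**Further compounds**

F1 | step 4 | rac-4-hydroxy-2,2,6-trimethylcyclohexan-1-one (cis/trans mixture) | CC1CC(O)CC(C)(C)C1=O
F2 | step 4 | 2,6,6-trimethylcyclohex-2-ene-1,4-dione | CC1=CC(=O)CC(C)(C)C1=O
F3 | step 14 | (1R)-4-[(3E,5E,7E,9E)-3,10-dimethyl-12-(trimethylsilyl)dodeca-3,5,7,9-tetraene-1,11-diyn-1-yl]-3,5,5-trimethylcyclohex-3-en-1-yl acetate | CC(=O)O[C@@H]1CC(C)=C(C#C/C(C)=C/C=C/C=C/C=C(C)/C#C[Si](C)(C)C)C(C)(C)C1
F4 | step 14 | (1R)-4-[(3E,5E,7E,9E)-3,10-dimethyldodeca-3,5,7,9-tetraene-1,11-diyn-1-yl]-3,5,5-trimethylcyclohex-3-en-1-yl acetate | CC(=O)O[C@@H]1CC(C)=C(C#C/C(C)=C/C=C/C=C/C=C(C)/C#C)C(C)(C)C1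
F5 | step 22 | 3-{(E)-2-[(1S,4S,6R)-4-hydroxy-2,2,6-trimethyl-7-oxabicyclo[4.1.0]heptan-1-yl]ethenyl}furan-2(5H)-one | O=C1OCC=C1/C=C/[C@@]12O[C@]1(C)C[C@@H](O)CC2(C)C
F6 | step 22 | pyrrhoxanthin O-tert-butyldimethylsilyl ether (silyl on the ring B hydroxyl) | CC(=O)O[C@@H]1CC(C)=C(C#C/C(C)=C/C=C/C=C/C=C(C)/C=C2C=C(/C=C/[C@@]34O[C@]3(C)C[C@@H](O[Si](C)(C)C(C)(C)C)CC4(C)C)C(=O)O/2)C(C)(C)C1
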